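**Plan**

The target is an achiral diaryl ether that links C5 of a 6,7-dihydroxycoumarin (unit B) to C6 of a 7-hydroxycoumarin (unit A). It has no stereocentre, so nothing has to be set; the only stereo element on the way, an E enol ether, is consumed.
Retrosynthesis: pyranone A is cut at O1–C2 and C4–C4a (Pechmann). Benzene ring A is then taken apart at C4a–C5, C4a–C8a, C7–C8 and C6–C7 into a β-aryloxyvinyl diazoketone and ethoxyacetylene. The diazo group, the enol-ether C–O bond (oxa-Michael to butynone) and pyranone B (intramolecular Wittig) are removed next, which leads to 3,4,5-trimethoxyphenol.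
Enabling feature: ring A carries a resorcinol-type pair of oxygens, C7–OH and the lactone oxygen on C8a, flanking unsubstituted C8, and the ether oxygen on C6 is ortho to C7–OH and para to C8a. A vinylketene (C4a, C5, C6, C7) and an alkoxyacetylene (C8, C8a) deliver exactly this pattern on benzannulation, so the crowded diaryl ether oxygen can be installed beforehand as an unhindered enol ether.
Forward order: pyranone B (steps 1–4), aryloxy enone and diazoketone (steps 5–6), benzene ring A (step 7), global dealkylation and pyranone A (steps 8–9).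

Key step: step 7

Remark: the boron aryloxides present before aqueous work-up in steps 3 and 8 are mixtures of no single composition and carry no number; racemic malic acid is used in step 9 because its stereocentre is lost.

**Route**

Step 1
Reactants: 1 3,4,5-trimethoxyphenol
Product: 3 6-hydroxy-2,3,4-trimethoxybenzaldehyde, via aryl iminium salt 2 (not isolated)
Conditions: POCl3, DMF, 0 °C to rt; then H2O, 60 °C
Reagents that add atoms: N,N-dimethylformamide, CN(C)C=O (formyl carbon); water, O (aldehyde oxygen)
Why: Vilsmeier–Haack formylation: the chloroiminium ion made from DMF and POCl3 should attack one of the two equivalent positions ortho to the hydroxyl (each also para to a methoxy group), and hydrolysis of iminium salt 2 should release the salicylaldehyde.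

Step 2
Reactants: 3 6-hydroxy-2,3,4-trimethoxybenzaldehyde
Product: 4 2-formyl-3,4,5-trimethoxyphenyl chloroacetate
Conditions: ClCH2COCl, pyridine, CH2Cl2, 0 °C
Reagents that add atoms: chloroacetyl chloride, O=C(Cl)CCl
Why: Esterification of a phenol with an acid chloride, which labels the oxygen that is to become O1 of unit B and brings in C2 and C3; unlike a phosphonoacetate, the chloroacetate cannot olefinate the neighbouring aldehyde until a phosphine is added.

Step 3
Reactants: 4 2-formyl-3,4,5-trimethoxyphenyl chloroacetate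
Product: 5 2-formyl-3-hydroxy-4,5-dimethoxyphenyl chloroacetate
Conditions: BCl3, CH2Cl2, −78 to 0 °C; then H2O
Reagents that add atoms: none
Why: Chelation-controlled Lewis acid ether cleavage: BCl3 bound to the formyl oxygen reaches only the ortho methoxy group through a six-membered chelate, so this methyl ether alone should be cleaved (as MeCl) while the two remote methoxy groups and the aryl ester stay, as is usual for ortho-methoxybenzaldehydes.

Step 4
Reactants: 5 2-formyl-3-hydroxy-4,5-dimethoxyphenyl chloroacetate
Product: 8 5-hydroxy-6,7-dimethoxy-2H-chromen-2-one, via phosphonium chloride 6 (not isolated), via ester ylide 7 (not isolated)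
Conditions: PPh3, PhMe, 80 °C; then Et3N, 80 °C
Reagents that add atoms: none
Why: Intramolecular Wittig reaction: SN2 displacement of chloride by PPh3 gives salt 6, Et3N forms the stabilised ylide 7, and its closure on the ortho aldehyde should give the ring-enforced cis C3=C4 bond of the pyranone with loss of Ph3PO, a known way from salicylaldehyde haloacetates to 3,4-unsubstituted coumarins that here fixes which oxygen is O1 and leaves the C5 hydroxyl free.

Step 5
Reactants: 8 5-hydroxy-6,7-dimethoxy-2H-chromen-2-one; 9 but-3-yn-2-one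
Product: 10 (3E)-4-[(6,7-dimethoxy-2-oxo-2H-chromen-5-yl)oxy]but-3-en-2-one
Conditions: DABCO (10 mol %), CH2Cl2, 0 °C to rt
Reagents that add atoms: none
Why: Amine-catalysed oxa-Michael addition of a phenol to an ynone: DABCO adds to butynone, the zwitterion deprotonates the phenol, and addition–elimination of the phenoxide should give the thermodynamically preferred E β-aryloxy enone, so the hindered C5–O bond is made at an sp carbon that offers no steric resistance.

Step 6
Reactants: 10 (3E)-4-[(6,7-dimethoxy-2-oxo-2H-chromen-5-yl)oxy]but-3-en-2-one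
Product: 12 (3E)-1-diazo-4-[(6,7-dimethoxy-2-oxo-2H-chromen-5-yl)oxy]but-3-en-2-one, via trifluoroacetyl diketone 11 (not isolated)
Conditions: LiN(SiMe3)2, THF, −78 °C, then CF3CO2CH2CF3, aq. HCl work-up; then 4-AcNHC6H4SO2N3, Et3N, H2O, MeCN, rt
Reagents that add atoms: 4-acetamidobenzenesulfonyl azide, CC(=O)Nc1ccc(cc1)S(=O)(=O)N=[N+]=[N-] (the two diazo nitrogens)
Why: Detrifluoroacetylative diazo transfer: the kinetic lithium enolate of the methyl ketone (the only enolisable position) is acylated by the trifluoroacetate ester, and the activated diketone 11 should take the diazo group from the sulfonyl azide while its trifluoroacetyl group leaves on the sulfonamide nitrogen, a method made for α,β-unsaturated methyl ketones that avoids acid chlorides and diazomethane.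

Step 7
Reactants: 12 (3E)-1-diazo-4-[(6,7-dimethoxy-2-oxo-2H-chromen-5-yl)oxy]but-3-en-2-one; 13 ethoxyacetylene
Product: 18 5-(4-ethoxy-2-hydroxyphenoxy)-6,7-dimethoxy-2H-chromen-2-one, via vinylketene 14 (not isolated), via vinylcyclobutenone 15 (not isolated), via dienylketene 16 (not isolated), via cyclohexadienone 17 (not isolated)
Conditions: 13 (5 equiv), ClCH2CH2Cl (0.02 M), hν (440 nm LEDs, flow), rt; then PhMe, 80 °C
Reagents that add atoms: none
Why: This is a Danheiser benzannulation in its photochemical Wolff form, a known reaction of α,β-unsaturated diazoketones with alkoxyacetylenes. Irradiation into the weak long-wavelength diazo band, where the coumarin should be transparent, expels N2 while the vinyl carbon C5 shifts from the carbonyl carbon C7 to the former diazo carbon C4a, which gives vinylketene 14. The hydrogen-bearing, nucleophilic carbon of ethoxyacetylene (C8) bonds to the electrophilic ketene carbon C7 and the oxygen-bearing carbon (C8a) bonds to C4a, a [2+2] cycloaddition that closes the four-membered ring of 15. On warming, that ring opens by a conrotatory four-electron electrocyclic reaction (C4a–C7 breaks) to dienylketene 16, and benzene ring A is closed by a disrotatory six-electron electrocyclisation that forms C6–C7, after which dienone 17 tautomerises to the phenol. No stereocentre survives, since the sp3 carbons of 15 and 17 are transient. The one selectivity needed is regiochemical (ethoxy carbon meta to the new hydroxyl and para to the aryloxy group) and it follows from the fixed polarity of the ynol ether; excess alkyne and high dilution should keep the ketenes from acylating the product phenol.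

Step 8
Reactants: 18 5-(4-ethoxy-2-hydroxyphenoxy)-6,7-dimethoxy-2H-chromen-2-one
Product: 19 5-(2,4-dihydroxyphenoxy)-6,7-dihydroxy-2H-chromen-2-one
Conditions: BBr3 (6 equiv), CH2Cl2, −78 °C to rt; then H2O
Reagents that add atoms: none
Why: Lewis acid dealkylation of aryl alkyl ethers with BBr3: bromide attacks the methyl and ethyl carbons of the boron-complexed ethers, whereas the diaryl ether offers no carbon for SN2 attack and the lactone is only complexed, so all four phenols should be freed with both rings and the ether link intact.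

Step 9
Reactants: 19 5-(2,4-dihydroxyphenoxy)-6,7-dihydroxy-2H-chromen-2-one
Product: 20 6,7-dihydroxy-5-[(7-hydroxy-2-oxo-2H-chromen-6-yl)oxy]-2H-chromen-2-one
Conditions: DL-malic acid (1.1 equiv), conc. H2SO4, 100 °C
Reagents that add atoms: DL-malic acid, OC(=O)CC(O)C(=O)O (C2, C3, C4 and the carbonyl oxygen of pyranone A)
Why: von Pechmann coumarin synthesis in its malic acid form: H2SO4 degrades malic acid to formylacetic acid, which should attack the resorcinol ring of 19 at the carbon para to the future C7 hydroxyl and ortho to the future O1 (the site that reacts when hydroxyquinol is converted into esculetin) and then lactonise onto that oxygen, while ring B, deactivated by its pyranone, should react more slowly.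

**Compound list**

1 | 3,4,5-trimethoxyphenol | COc1cc(O)cc(OC)c1OC | starting material
2 | N-[(6-hydroxy-2,3,4-trimethoxyphenyl)methylidene]-N-methylmethanaminium dichlorophosphate | C[N+](C)=Cc1c(O)cc(OC)c(OC)c1OC.[O-]P(=O)(Cl)Cl | intermediate
3 | 6-hydroxy-2,3,4-trimethoxybenzaldehyde | O=Cc1c(O)cc(OC)c(OC)c1OC | intermediate
4 | 2-formyl-3,4,5-trimethoxyphenyl chloroacetate | O=Cc1c(OC(=O)CCl)cc(OC)c(OC)c1OC | intermediate
5 | 2-formyl-3-hydroxy-4,5-dimethoxyphenyl chloroacetate | O=Cc1c(OC(=O)CCl)cc(OC)c(OC)c1O | intermediate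
6 | [2-(2-formyl-3-hydroxy-4,5-dimethoxyphenoxy)-2-oxoethyl]triphenylphosphonium chloride | O=Cc1c(OC(=O)C[P+](c2ccccc2)(c2ccccc2)c2ccccc2)cc(OC)c(OC)c1O.[Cl-] | intermediate
7 | 2-formyl-3-hydroxy-4,5-dimethoxyphenyl 2-(triphenylphosphoranylidene)acetate | O=Cc1c(OC(=O)C=P(c2ccccc2)(c2ccccc2)c2ccccc2)cc(OC)c(OC)c1O | intermediate
8 | 5-hydroxy-6,7-dimethoxy-2H-chromen-2-one | COc1cc2oc(=O)ccc2c(O)c1OC | intermediate
9 | but-3-yn-2-one | CC(=O)C#C | starting material
10 | (3E)-4-[(6,7-dimethoxy-2-oxo-2H-chromen-5-yl)oxy]but-3-en-2-one | CC(=O)/C=C/Oc1c(OC)c(OC)cc2oc(=O)ccc12 | intermediate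
11 | (5E)-1,1,1-trifluoro-6-[(6,7-dimethoxy-2-oxo-2H-chromen-5-yl)oxy]hex-5-ene-2,4-dione | O=C(CC(=O)/C=C/Oc1c(OC)c(OC)cc2oc(=O)ccc12)C(F)(F)F | intermediate
12 | (3E)-1-diazo-4-[(6,7-dimethoxy-2-oxo-2H-chromen-5-yl)oxy]but-3-en-2-one | [N-]=[N+]=CC(=O)/C=C/Oc1c(OC)c(OC)cc2oc(=O)ccc12 | intermediate
13 | ethoxyacetylene (ethoxyethyne) | C#COCC | starting material
14 | (3E)-4-[(6,7-dimethoxy-2-oxo-2H-chromen-5-yl)oxy]buta-1,3-dien-1-one | O=C=C/C=C/Oc1c(OC)c(OC)cc2oc(=O)ccc12 | intermediate
15 | 4-{(E)-2-[(6,7-dimethoxy-2-oxo-2H-chromen-5-yl)oxy]ethenyl}-3-ethoxycyclobut-2-en-1-one (racemic) | CCOC1=CC(=O)C1/C=C/Oc2c(OC)c(OC)cc3oc(=O)ccc23 | intermediate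
16 | (3E,5E)-6-[(6,7-dimethoxy-2-oxo-2H-chromen-5-yl)oxy]-3-ethoxyhexa-1,3,5-trien-1-one | O=C=C/C(OCC)=C\C=C\Oc1c(OC)c(OC)cc2oc(=O)ccc12 | intermediate
17 | 6-[(6,7-dimethoxy-2-oxo-2H-chromen-5-yl)oxy]-3-ethoxycyclohexa-2,4-dien-1-one (racemic) | CCOC1=CC(=O)C(Oc2c(OC)c(OC)cc3oc(=O)ccc23)C=C1 | intermediate
18 | 5-(4-ethoxy-2-hydroxyphenoxy)-6,7-dimethoxy-2H-chromen-2-one | CCOc1ccc(Oc2c(OC)c(OC)cc3oc(=O)ccc23)c(O)c1 | intermediate
19 | 5-(2,4-dihydroxyphenoxy)-6,7-dihydroxy-2H-chromen-2-one | Oc1ccc(Oc2c(O)c(O)cc3oc(=O)ccc23)c(O)c1 | intermediate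
20 | 6,7-dihydroxy-5-[(7-hydroxy-2-oxo-2H-chromen-6-yl)oxy]-2H-chromen-2-one | O=c1ccc2cc(Oc3c(O)c(O)cc4oc(=O)ccc34)c(O)cc2o1 | target

**Step count**

Total: 9 steps. Longest linear sequence: 9 steps (1 to 20); 9 and 13 are bought.

**Steps most likely to fail**

Step 7 (benzannulation). If the diazo band absorbs too weakly at 440 nm and shorter wavelengths are needed, light absorption by the coumarin and its [2+2] photodimerisation would compete with loss of nitrogen. The ketenes may also be intercepted by the product phenol or by traces of water before the alkyne adds, and the thermal ring opening and closure may stall at the cyclobutenone stage. The fallback gives up building ring A and buys it instead, setting out from 8. Nucleophilic aromatic substitution of 8 on 2-fluoro-5-methoxybenzaldehyde (K2CO3, DMF, 110 °C), where the ortho formyl group activates the fluoride, should give 2-[(6,7-dimethoxy-2-oxo-2H-chromen-5-yl)oxy]-5-methoxybenzaldehyde F1. Baeyer–Villiger oxidation with mCPBA (CH2Cl2, rt), in which the ortho aryloxy donor favours aryl migration, should give 2-[(6,7-dimethoxy-2-oxo-2H-chromen-5-yl)oxy]-5-methoxyphenyl formate F2. BBr3 (CH2Cl2, −78 °C to rt, aqueous work-up) should then cleave the three methyl ethers and the formate, so that the route is rejoined at 19.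

Step 6 (diazo transfer). The amide base, or triethylamine and water in the second stage, may expel the aryloxide from the vinylogous ester carbon by addition–elimination or open the lactone before diazo transfer is complete; trifluoroacetylation may also be incomplete. The fallback sets out from 8 and avoids both strong base and aqueous amine. DABCO-catalysed addition of 8 to tert-butyl propiolate should give tert-butyl (2E)-3-[(6,7-dimethoxy-2-oxo-2H-chromen-5-yl)oxy]prop-2-enoate F3. Trifluoroacetic acid in CH2Cl2 should free (2E)-3-[(6,7-dimethoxy-2-oxo-2H-chromen-5-yl)oxy]prop-2-enoic acid F4. Oxalyl chloride with catalytic DMF should give (2E)-3-[(6,7-dimethoxy-2-oxo-2H-chromen-5-yl)oxy]prop-2-enoyl chloride F5. Acylation of excess diazomethane (Et2O, 0 °C, the first stage of an Arndt–Eistert sequence) should deliver 12, where the route is rejoined; the electron-rich β-aryloxy alkene is a poor dipolarophile, so pyrazoline formation should stay minor.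

Step 9 (Pechmann annulation). Sulfonation and oxidative breakdown of the polyphenol in hot sulfuric acid may compete. Site selectivity may also be lost through annulation on ring B (C8 with the C7 hydroxyl) or through a second annulation. The fallback sets out from 18 and builds pyranone A stepwise, so that only ring A ever carries the carbon needed for a lactone. Vilsmeier–Haack formylation of 18 (POCl3, DMF) para to the free hydroxyl and ortho to the ethoxy group should pass through N-({5-[(6,7-dimethoxy-2-oxo-2H-chromen-5-yl)oxy]-2-ethoxy-4-hydroxyphenyl}methylidene)-N-methylmethanaminium dichlorophosphate F6. Hydrolysis should give 5-[(6,7-dimethoxy-2-oxo-2H-chromen-5-yl)oxy]-2-ethoxy-4-hydroxybenzaldehyde F7. BBr3 should then free 5-[(6,7-dihydroxy-2-oxo-2H-chromen-5-yl)oxy]-2,4-dihydroxybenzaldehyde F8. Wittig olefination with Ph3P=CHCO2Et in N,N-diethylaniline at reflux should form ethyl (2E)-3-{5-[(6,7-dihydroxy-2-oxo-2H-chromen-5-yl)oxy]-2,4-dihydroxyphenyl}prop-2-enoate F9, which at that temperature should isomerise and lactonise to 20.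

**Further compounds**

F1 | step 7 | 2-[(6,7-dimethoxy-2-oxo-2H-chromen-5-yl)oxy]-5-methoxybenzaldehyde | COc1ccc(Oc2c(OC)c(OC)cc3oc(=O)ccc23)c(C=O)c1
F2 | step 7 | 2-[(6,7-dimethoxy-2-oxo-2H-chromen-5-yl)oxy]-5-methoxyphenyl formate | COc1ccc(Oc2c(OC)c(OC)cc3oc(=O)ccc23)c(OC=O)c1
F3 | step 6 | tert-butyl (2E)-3-[(6,7-dimethoxy-2-oxo-2H-chromen-5-yl)oxy]prop-2-enoate | CC(C)(C)OC(=O)/C=C/Oc1c(OC)c(OC)cc2oc(=O)ccc12
F4 | step 6 | (2E)-3-[(6,7-dimethoxy-2-oxo-2H-chromen-5-yl)oxy]prop-2-enoic acid | OC(=O)/C=C/Oc1c(OC)c(OC)cc2oc(=O)ccc12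
F5 | step 6 | (2E)-3-[(6,7-dimethoxy-2-oxo-2H-chromen-5-yl)oxy]prop-2-enoyl chloride | ClC(=O)/C=C/Oc1c(OC)c(OC)cc2oc(=O)ccc12
F6 | step 9 | N-({5-[(6,7-dimethoxy-2-oxo-2H-chromen-5-yl)oxy]-2-ethoxy-4-hydroxyphenyl}methylidene)-N-methylmethanaminium dichlorophosphate | CCOc1cc(O)c(Oc2c(OC)c(OC)cc3oc(=O)ccc23)cc1C=[N+](C)C.[O-]P(=O)(Cl)Cl
F7 | step 9 | 5-[(6,7-dimethoxy-2-oxo-2H-chromen-5-yl)oxy]-2-ethoxy-4-hydroxybenzaldehyde | CCOc1cc(O)c(Oc2c(OC)c(OC)cc3oc(=O)ccc23)cc1C=O
F8 | step 9 | 5-[(6,7-dihydroxy-2-oxo-2H-chromen-5-yl)oxy]-2,4-dihydroxybenzaldehyde | O=Cc1cc(Oc2c(O)c(O)cc3oc(=O)ccc23)c(O)cc1O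
F9 | step 9 | ethyl (2E)-3-{5-[(6,7-dihydroxy-2-oxo-2H-chromen-5-yl)oxy]-2,4-dihydroxyphenyl}prop-2-enoate | CCOC(=O)/C=C/c1cc(Oc2c(O)c(O)cc3oc(=O)ccc23)c(O)cc1O
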